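**Assumption:** the target has no stereocentre and no hindered biaryl axis (the C4 aryl group has no ortho substituent), so the single achiral structure drawn is the compound to be made and no stereocontrol is needed.

## Retrosynthetic overview

1. Ring A is bought with three of its four oxygens as 3,5-dimethoxyphenol 1; one ortho-oxygenation gives o-quinone 2, which carries all four.
2. Ring B is bought as 4-ethynyl-1,2-dimethoxybenzene 3; formylation of the alkyne gives ynal 4, which supplies C2, C3, C4 and the aryl group.
3. Key disconnection: the C4–C4a bond and the O1–C2 lactone bond, both made in one carbene-catalysed redox annulation of 2 with 4 (new). Quinone 2 oxidises the carbene-bound aldehyde and is reduced to catechol 5, which attacks alkynoyl azolium 6 through carbon and oxygen to give target 7 with the 8-OH free.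
4. Ring order: rings A and B are bought; ring C (the pyranone) is the only ring built and is closed in the last step. No protecting groups are used.

## Route

**Step 1**
Reactants: 1 3,5-dimethoxyphenol
Product: 2 3,5-dimethoxycyclohexa-3,5-diene-1,2-dione (3,5-dimethoxy-1,2-benzoquinone)
Conditions: IBX (1.1 equiv), DMF, rt, 1 h, dark; cold aqueous wash, used the same day
Reagents that add atoms: 2-iodoxybenzoic acid (IBX), O=C1OI(=O)(O)c2ccccc12
Why: IBX binds the phenol oxygen and delivers one oxygen atom intramolecularly to the ortho carbon (the two ortho positions of 1 are equivalent), and the iodine-bound catechol then collapses to the o-quinone with 2-iodobenzoic acid as the spent reagent; this is the established regioselective ortho-oxygenation of electron-rich phenols by pentavalent iodine.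

**Step 2**
Reactants: 3 4-ethynyl-1,2-dimethoxybenzene
Product: 4 3-(3,4-dimethoxyphenyl)prop-2-ynal
Conditions: n-BuLi (1.05 equiv), THF, −78 °C; DMF (2 equiv), −78 °C to rt; inverse quench into 10% aq KH2PO4/MTBE, 0 °C
Reagents that add atoms: N,N-dimethylformamide (DMF), CN(C)C=O
Why: the lithium acetylide of 3 adds to DMF and the hemiaminal alkoxide persists until the buffered inverse quench, which releases the aldehyde while keeping dimethylamine protonated so it cannot add to the ynal (Bouveault-type formylation of a metal acetylide).

**Step 3**
Reactants: 2 3,5-dimethoxy-1,2-benzoquinone; 4 3-(3,4-dimethoxyphenyl)prop-2-ynal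
Product: 7 target coumarin 8-hydroxy-5,7-dimethoxy-4-(3,4-dimethoxyphenyl)-2H-chromen-2-one, via 3,5-dimethoxybenzene-1,2-diol 5 (not isolated), via alkynoyl triazolium ion 6 (not isolated)
Conditions: 2-(2,4,6-trimethylphenyl)-6,7-dihydro-5H-pyrrolo[2,1-c][1,2,4]triazol-2-ium chloride (10 mol %), K2CO3 (20 mol %), 4 Å MS, toluene/THF 4:1, 0 °C to rt; 2 (1.1 equiv) and 4 (1.0 equiv) added together over 2 h
Reagents that add atoms: none
Why: Proposed new method: a carbene-catalysed redox-relay [3+3] annulation in which the o-quinone is the stoichiometric oxidant and, once reduced, the C,O-bis-nucleophile. The carbene adds to the aldehyde of 4, and quinone 2 takes two electrons and one proton from this adduct, so alkynoyl azolium 6 and the monoanion of catechol 5 form as an ion pair. The phenoxide oxygen of 5 next to the free C–H then directs its ortho carbon (para to one OMe, ortho to the other) onto the alkyne β-carbon of 6, by conjugate addition or by 1,2-addition and [3,3] shift, which makes the C4–C4a bond. The same oxygen acylates intramolecularly, closing the lactone and releasing the carbene; the second catechol oxygen is left as the 8-OH, since it has no free ortho carbon and its O-acylation is reversible. The overall reaction is an atom-for-atom addition of 2 to 4 with no by-product. The closest known reaction types are oxidative N-heterocyclic-carbene catalysis with quinone oxidants, and the Coates–Claisen-type annulation of α,β-unsaturated or alkynoyl azoliums with enols, naphthols and electron-rich phenols to pyranones and dihydrocoumarins; what has not been shown is the use of the reduced oxidant as the annulation partner.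

## Compound list

1 | 3,5-dimethoxyphenol | COc1cc(O)cc(OC)c1 | starting material
2 | 3,5-dimethoxycyclohexa-3,5-diene-1,2-dione (3,5-dimethoxy-1,2-benzoquinone) | COC1=CC(OC)=CC(=O)C1=O | intermediate
3 | 4-ethynyl-1,2-dimethoxybenzene | COc1ccc(C#C)cc1OC | starting material
4 | 3-(3,4-dimethoxyphenyl)prop-2-ynal | COc1ccc(C#CC=O)cc1OC | intermediate
5 | 3,5-dimethoxybenzene-1,2-diol | COc1cc(OC)c(O)c(O)c1 | intermediate (formed in the flask in step 3, not isolated)
6 | alkynoyl triazolium ion, 3-[3-(3,4-dimethoxyphenyl)prop-2-ynoyl]-2-(2,4,6-trimethylphenyl)-6,7-dihydro-5H-pyrrolo[2,1-c][1,2,4]triazol-2-ium (cation, paired in the flask with the monoanion of 5) | COc1ccc(C#CC(=O)c2n3CCCc3n[n+]2-c2c(C)cc(C)cc2C)cc1OC | intermediate (formed in the flask in step 3, not isolated)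
7 | 8-hydroxy-5,7-dimethoxy-4-(3,4-dimethoxyphenyl)-2H-chromen-2-one (8-hydroxy-5,7,3',4'-tetramethoxy-4-phenylcoumarin) | COc1ccc(-c2cc(=O)oc3c(O)c(OC)cc(OC)c23)cc1OC | target

## Step count and risks

Total step count: 3. Longest linear sequence: 2 steps (1 to 2 to 7, or 3 to 4 to 7).

**Most likely to fail, first: step 3 (the proposed new annulation).** The main risks are:
- oxygen attack in place of carbon attack on 6 (oxa-Michael addition leading to benzodioxole or benzodioxepinone products);
- internal redox isomerisation of the carbene-bound ynal before 2 oxidises it;
- carbene–quinone adducts;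
- coupling of 5 with unreacted 2.

The joint slow addition and the non-polar medium are chosen against these. Traces of 2-iodobenzoic acid from step 1 would quench the catalytic base, so they must be washed out with cold dilute NaHCO3 first.

Fallback (known chemistry): set out from 2 and reduce it with aqueous Na2S2O4 in EtOAc to the isolated catechol 5. Condense 5 with commercial ethyl 3-(3,4-dimethoxyphenyl)-3-oxopropanoate F1 in CF3CO2H at rt to 40 °C (Pechmann condensation). Only the hydroxyl next to the free ring C–H can close the ring, so the same 8-hydroxy regiochemistry results, with loss of ethanol and water. The fallback comes back to the route at 7 and does not need ynal 4.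

**Second: step 1 (o-quinone formation).** The electron-rich quinone 2 may over-oxidise, hydrolyse at its vinylogous ester during work-up, or dimerise on concentration.

Fallback: set out from 1 and formylate it ortho-selectively (MgCl2, Et3N, paraformaldehyde, MeCN, reflux; Casnati–Skattebøl formylation) to 2-hydroxy-4,6-dimethoxybenzaldehyde F2. Subject F2 to Dakin oxidation (H2O2, NaOH, aqueous THF, 0 °C); this passes through 2-hydroxy-4,6-dimethoxyphenyl formate F3, which is hydrolysed in the same flask to catechol 5. Here 5 is isolated as a stable compound that can be purified. Oxidise 5 with Ag2O and Na2SO4 in Et2O at rt, then filter and evaporate; the fallback comes back to the route at 2, free of acid, just before step 3.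

**Third: step 2 (ynal formation).** Dimethylamine set free on work-up can add to the ynal, and the ynal can polymerise on concentration.

Fallback: set out from 3, deprotonate with n-BuLi in THF and add paraformaldehyde to give 3-(3,4-dimethoxyphenyl)prop-2-yn-1-ol F4. Oxidise F4 with activated MnO2 in CH2Cl2 at rt. This amine-free two-step route comes back at 4.

## Further compounds

F1 | step 3 | ethyl 3-(3,4-dimethoxyphenyl)-3-oxopropanoate | CCOC(=O)CC(=O)c1ccc(OC)c(OC)c1
F2 | step 1 | 2-hydroxy-4,6-dimethoxybenzaldehyde | COc1cc(O)c(C=O)c(OC)c1
F3 | step 1 | 2-hydroxy-4,6-dimethoxyphenyl formate | COc1cc(O)c(OC=O)c(OC)c1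
F4 | step 2 | 3-(3,4-dimethoxyphenyl)prop-2-yn-1-ol | COc1ccc(C#CCO)cc1OC
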